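**Plan**

- Cuts, in retrosynthetic order: the five benzyl ethers; the C2–aryl bond of unit 2 (the 4-methoxyphenyl flavanone, made by 1,4-arylation of a chromone); C3 of unit 1 (cis to trans); ring C of unit 1 at O1–C8a and C4–C4a together; the Cα–Cβ aldol bond; the CH2–C8 bond to the chromone.
- Feature used: in ring A of unit 1 the ring oxygen sits on C8a and the ketone carbon C4 on the neighbouring C4a, which has the C5 oxygen on its other side. A 3-alkoxybenzyne takes a nucleophile meta to the alkoxy group and leaves the carbanion ortho to it, so 3,5-bis(benzyloxy)benzyne supplies C8a–O1 and C4a–C4 in one operation and brings ring A complete.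
- Forward order: the chromone (rings A and C of unit 2) is there from the start; rings A and C of unit 1 arise in the aryne step; ring C of unit 2 reaches the flavanone level last.
- Helpers: an O–SiMe3 group (releases the alkoxide with the same fluoride that releases the aryne) and a morpholine amide (holds C4 as a tetrahedral adduct until the quench); both leave in the key step.
- Stereochemistry: C2 of unit 1 from an Evans syn-aldol with (R)-4-benzyloxazolidinone; C3 of unit 1 by equilibration to 2,3-trans; C2 of unit 2 from ligand-controlled palladium-catalysed conjugate arylation.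

Key step: step 11

Remark: the target is read as a 2,3-trans (2R,3S) flavanone (unit 1) joined through C3 to C8 of a (2S)-flavanone (unit 2); trans is taken to be the thermodynamically preferred arrangement at C2/C3 of unit 1.

**Route**

Step 1
Reactants: 1 5,7-dihydroxy-4H-chromen-4-one
Product: 2 5,7-bis(benzyloxy)-4H-chromen-4-one
Conditions: BnBr (2.5 equiv), K2CO3, DMF, 60 °C
Reagents that add atoms: benzyl bromide, BrCc1ccccc1
Why: Williamson etherification, in which warm K2CO3/DMF should also benzylate the chelated 5-OH while the chromone has no other site that reacts.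

Step 2
Reactants: 2 5,7-bis(benzyloxy)-4H-chromen-4-one
Product: 3 5,7-bis(benzyloxy)-8-iodo-4H-chromen-4-one
Conditions: NIS (1.05 equiv), TFA (0.3 equiv), MeCN, 0 °C to rt
Reagents that add atoms: N-iodosuccinimide, O=C1CCC(=O)N1I
Why: Electrophilic aromatic iodination, expected at C8 (activated by both benzyloxy groups and O1, less hindered than C6 between two benzyloxy groups) as with 5,7-dialkoxyflavones; the position is to be confirmed by NOE/HMBC.

Step 3
Reactants: 3 5,7-bis(benzyloxy)-8-iodo-4H-chromen-4-one; 4 (2-tert-butoxy-2-oxoethyl)zinc bromide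
Product: 5 tert-butyl 2-[5,7-bis(benzyloxy)-4-oxo-4H-chromen-8-yl]acetate
Conditions: Pd2(dba)3 (2.5 mol %), XPhos (10 mol %), THF, 60 °C
Reagents that add atoms: none
Why: Negishi-type coupling of a Reformatsky zinc enolate with an aryl iodide (ester alpha-arylation); the mild zinc reagent should leave the chromone enone and benzyl ethers alone and the bulky biarylphosphine should cope with the two ortho substituents.

Step 4
Reactants: 5 tert-butyl 2-[5,7-bis(benzyloxy)-4-oxo-4H-chromen-8-yl]acetate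
Product: 6 2-[5,7-bis(benzyloxy)-4-oxo-4H-chromen-8-yl]acetic acid
Conditions: TFA/CH2Cl2 (1:4), 0 °C to rt
Reagents that add atoms: none
Why: Acidolysis of the tert-butyl ester (loss of isobutene); the benzyl ethers on the electron-poor chromone ring should survive the short exposure.

Step 5
Reactants: 6 2-[5,7-bis(benzyloxy)-4-oxo-4H-chromen-8-yl]acetic acid; 7 (R)-4-benzyl-1,3-oxazolidin-2-one
Product: 9 (R)-4-benzyl-3-{2-[5,7-bis(benzyloxy)-4-oxo-4H-chromen-8-yl]acetyl}-1,3-oxazolidin-2-one, via mixed pivalic anhydride 8 (not isolated)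
Conditions: PivCl, Et3N, THF, −20 °C; then 7, LiCl, rt
Reagents that add atoms: none
Why: N-acylation of the oxazolidinone through the mixed pivalic anhydride (LiCl-promoted), a standard way to load arylacetic acids onto the auxiliary without strong base.

Step 6
Reactants: 9 (R)-4-benzyl-3-{2-[5,7-bis(benzyloxy)-4-oxo-4H-chromen-8-yl]acetyl}-1,3-oxazolidin-2-one; 10 4-(benzyloxy)benzaldehyde
Product: 12 (4R)-4-benzyl-3-{(2R,3R)-2-[5,7-bis(benzyloxy)-4-oxo-4H-chromen-8-yl]-3-[4-(benzyloxy)phenyl]-3-hydroxypropanoyl}-1,3-oxazolidin-2-one, via Z-boron enolate 11 (not isolated)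
Conditions: n-Bu2BOTf (2.3 equiv), i-Pr2NEt (2.6 equiv), CH2Cl2, −78 to 0 °C; 10, −78 to 0 °C; pH 7 buffer, MeOH, H2O2, 0 °C
Reagents that add atoms: none
Why: Evans syn-aldol through the Z-boron enolate and a Zimmerman–Traxler chair, in which the (R)-auxiliary should set the (2R,3R) adduct (the R carbinol becomes C2 of unit 1); the extra equivalent of boron triflate is there to saturate the Lewis-basic chromone carbonyl.

Step 7
Reactants: 12 (4R)-4-benzyl-3-{(2R,3R)-2-[5,7-bis(benzyloxy)-4-oxo-4H-chromen-8-yl]-3-[4-(benzyloxy)phenyl]-3-hydroxypropanoyl}-1,3-oxazolidin-2-one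
Product: 13 (2R,3R)-2-[5,7-bis(benzyloxy)-4-oxo-4H-chromen-8-yl]-3-[4-(benzyloxy)phenyl]-3-hydroxy-1-(morpholin-4-yl)propan-1-one
Conditions: morpholine, AlMe3, CH2Cl2, −20 to 0 °C; aqueous Rochelle salt
Reagents that add atoms: morpholine, C1COCCN1
Why: Aluminium-amide (Weinreb-type) aminolysis of the imide, directed to the exocyclic carbonyl by the aluminium alkoxide of the beta-hydroxyl; it frees the auxiliary and installs the amide needed in step 11.

Step 8
Reactants: 13 (2R,3R)-2-[5,7-bis(benzyloxy)-4-oxo-4H-chromen-8-yl]-3-[4-(benzyloxy)phenyl]-3-hydroxy-1-(morpholin-4-yl)propan-1-one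
Product: 14 (2R,3R)-2-[5,7-bis(benzyloxy)-4-oxo-4H-chromen-8-yl]-3-[4-(benzyloxy)phenyl]-1-(morpholin-4-yl)-3-[(trimethylsilyl)oxy]propan-1-one
Conditions: TMSCl, imidazole, CH2Cl2, 0 °C
Reagents that add atoms: chlorotrimethylsilane, C[Si](C)(C)Cl
Why: Routine O-silylation; the trimethylsilyl ether removes the O–H proton and is the fluoride-labile mask of the alkoxide for step 11.

Step 9
Reactants: 15 3,5-bis(benzyloxy)phenol
Product: 16 3,5-bis(benzyloxy)-2-bromophenol
Conditions: NBS (1.0 equiv), CH2Cl2, −78 to −20 °C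
Reagents that add atoms: N-bromosuccinimide, O=C1CCC(=O)N1Br
Why: Electrophilic bromination ortho to the phenol, expected at C2 (two equivalent sites) in preference to C4, which lies between two benzyloxy groups.

Step 10
Reactants: 16 3,5-bis(benzyloxy)-2-bromophenol
Product: 19 3,5-bis(benzyloxy)-2-(trimethylsilyl)phenyl trifluoromethanesulfonate, via aryl silyl ether 17 (not isolated), via lithium silylphenolate 18 (not isolated)
Conditions: HMDS, THF, 70 °C, evaporation; n-BuLi, THF, −100 to −78 °C; Tf2O, −78 °C to rt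
Reagents that add atoms: hexamethyldisilazane, C[Si](C)(C)N[Si](C)(C)C; trifluoromethanesulfonic anhydride, O=S(=O)(OS(=O)(=O)C(F)(F)F)C(F)(F)F
Why: Standard route to 2-silylaryl triflate aryne precursors: O-silylation, bromine–lithium exchange that triggers the 1,3 O-to-C silyl shift (retro-Brook), then O-triflation of the phenolate.

Step 11
Reactants: 14 (2R,3R)-2-[5,7-bis(benzyloxy)-4-oxo-4H-chromen-8-yl]-3-[4-(benzyloxy)phenyl]-1-(morpholin-4-yl)-3-[(trimethylsilyl)oxy]propan-1-one; 19 3,5-bis(benzyloxy)-2-(trimethylsilyl)phenyl trifluoromethanesulfonate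
Product: 22 (2R,3R)-5,7-bis(benzyloxy)-2-[4-(benzyloxy)phenyl]-3-[5,7-bis(benzyloxy)-4-oxo-4H-chromen-8-yl]chroman-4-one (2,3-cis), via aryne 20 (not isolated), via hemiaminal caesium alkoxide 21 (not isolated)
Conditions: CsF (4 equiv), 18-crown-6, THF, 0 °C to rt, 19 (1.5 equiv) added slowly; AcOH, then pH 7 buffer, 0 °C
Reagents that add atoms: none
Why: Proposed new method: fluoride removes the O–SiMe3 group of 14 and, by attack on the C–SiMe3 group of 19 with loss of triflate, releases aryne 20; the alkoxide adds to the aryne carbon meta to the flanking benzyloxy group (the future C8a), because that alkoxy group distorts the aryne and stabilises the carbanion developing ortho to it (the future C4a), and this carbanion is acylated by the morpholine amide to give adduct 21, which loses morpholine only at the acetic acid quench. The closest known reaction type is the fluoride-mediated annulation of arynes with methyl salicylates to xanthones (phenoxide addition, then internal acyl capture), together with aryne acyl-alkylation of beta-keto esters; new here are an aliphatic aldol-type alkoxide as nucleophile and an amide as internal electrophile. Ring C of unit 1 is closed by intermolecular O1–C8a bond formation followed by 6-exo-trig attack of the C4a carbanion on the amide carbonyl, and ring A arrives complete with its 5- and 7-oxygens. No stereocentre of the target is created: C2 keeps the R configuration of the aldol carbinol because its C–O bond is never broken, and C3 is carried over from the aldol (any epimerisation there is corrected in step 12). The step needs O-arylation to outrun retro-aldol cleavage and protonation of the aryl anion, which the amide (a poor enolate leaving group), the absence of any O–H in aprotic THF and the slow addition of 19 should secure; it also needs the ketone not to meet base, since a flavanone enolate would open by E1cB, and the persistence of 21 until the buffered quench should secure that.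

Step 12
Reactants: 22 (2R,3R)-5,7-bis(benzyloxy)-2-[4-(benzyloxy)phenyl]-3-[5,7-bis(benzyloxy)-4-oxo-4H-chromen-8-yl]chroman-4-one (2,3-cis)
Product: 23 (2R,3S)-5,7-bis(benzyloxy)-2-[4-(benzyloxy)phenyl]-3-[5,7-bis(benzyloxy)-4-oxo-4H-chromen-8-yl]chroman-4-one (2,3-trans)
Conditions: DBU (0.2 equiv), CH2Cl2/MeOH (4:1), 0 °C to rt
Reagents that add atoms: none
Why: Base-catalysed enolisation and reprotonation at C3 under thermodynamic control should give the trans isomer with both aryl groups equatorial; the protic co-solvent makes reprotonation faster than E1cB ring opening, so C2 is not touched.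

Step 13
Reactants: 23 (2R,3S)-5,7-bis(benzyloxy)-2-[4-(benzyloxy)phenyl]-3-[5,7-bis(benzyloxy)-4-oxo-4H-chromen-8-yl]chroman-4-one (2,3-trans); 24 (4-methoxyphenyl)boronic acid
Product: 25 (2S)-5,7-bis(benzyloxy)-8-{(2R,3S)-5,7-bis(benzyloxy)-2-[4-(benzyloxy)phenyl]-4-oxochroman-3-yl}-2-(4-methoxyphenyl)chroman-4-one
Conditions: Pd(OCOCF3)2 (10 mol %), (R)-4-tert-butyl-2-(pyridin-2-yl)-4,5-dihydrooxazole (12 mol %), NH4PF6 (30 mol %), H2O (5 equiv), ClCH2CH2Cl, 60 °C
Reagents that add atoms: none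
Why: Palladium-catalysed asymmetric conjugate addition of an arylboronic acid to a chromone with a pyridine–oxazoline ligand, under catalyst control; the (R)-ligand is expected to give the (2S) centre by analogy with the known facial sense of the (S)-ligand on cyclic enones, and the near-neutral medium should leave both flavanones closed.

Step 14
Reactants: 25 (2S)-5,7-bis(benzyloxy)-8-{(2R,3S)-5,7-bis(benzyloxy)-2-[4-(benzyloxy)phenyl]-4-oxochroman-3-yl}-2-(4-methoxyphenyl)chroman-4-one
Product: 26 (2S)-8-[(2R,3S)-5,7-dihydroxy-2-(4-hydroxyphenyl)-4-oxochroman-3-yl]-5,7-dihydroxy-2-(4-methoxyphenyl)chroman-4-one (CNP0140544.1)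
Conditions: H2 (1 atm), 10% Pd/C, EtOAc/MeOH, rt
Reagents that add atoms: none
Why: Hydrogenolysis of the five benzyl ethers under neutral conditions should free all phenols, keep the methyl ether and leave the three stereocentres untouched (no base reaches the 4-hydroxyphenyl flavanone).

**Compound list**

1 | 5,7-dihydroxy-4H-chromen-4-one | O=c1ccoc2cc(O)cc(O)c12 | starting material
2 | 5,7-bis(benzyloxy)-4H-chromen-4-one | O=c1ccoc2cc(OCc3ccccc3)cc(OCc3ccccc3)c12 | intermediate
3 | 5,7-bis(benzyloxy)-8-iodo-4H-chromen-4-one | O=c1ccoc2c(I)c(OCc3ccccc3)cc(OCc3ccccc3)c12 | intermediate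
4 | (2-tert-butoxy-2-oxoethyl)zinc bromide | CC(C)(C)OC(=O)C[Zn]Br | starting material
5 | tert-butyl 2-[5,7-bis(benzyloxy)-4-oxo-4H-chromen-8-yl]acetate | CC(C)(C)OC(=O)Cc1c(OCc2ccccc2)cc(OCc2ccccc2)c2c(=O)ccoc12 | intermediate
6 | 2-[5,7-bis(benzyloxy)-4-oxo-4H-chromen-8-yl]acetic acid | OC(=O)Cc1c(OCc2ccccc2)cc(OCc2ccccc2)c2c(=O)ccoc12 | intermediate
7 | (R)-4-benzyl-1,3-oxazolidin-2-one | O=C1OC[C@@H](Cc2ccccc2)N1 | starting material
8 | mixed pivalic anhydride of 6 | CC(C)(C)C(=O)OC(=O)Cc1c(OCc2ccccc2)cc(OCc2ccccc2)c2c(=O)ccoc12 | intermediate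
9 | (R)-4-benzyl-3-{2-[5,7-bis(benzyloxy)-4-oxo-4H-chromen-8-yl]acetyl}-1,3-oxazolidin-2-one | O=C(Cc1c(OCc2ccccc2)cc(OCc2ccccc2)c2c(=O)ccoc12)N1C(=O)OC[C@H]1Cc1ccccc1 | intermediate
10 | 4-(benzyloxy)benzaldehyde | O=Cc1ccc(OCc2ccccc2)cc1 | starting material
11 | (Z)-dibutylboron enolate of 9 | CCCCB(CCCC)O/C(=C\c1c(OCc2ccccc2)cc(OCc2ccccc2)c2c(=O)ccoc12)N1C(=O)OC[C@H]1Cc1ccccc1 | intermediate
12 | (4R)-4-benzyl-3-{(2R,3R)-2-[5,7-bis(benzyloxy)-4-oxo-4H-chromen-8-yl]-3-[4-(benzyloxy)phenyl]-3-hydroxypropanoyl}-1,3-oxazolidin-2-one | O=C([C@H](c1c(OCc2ccccc2)cc(OCc2ccccc2)c2c(=O)ccoc12)[C@@H](O)c1ccc(OCc2ccccc2)cc1)N1C(=O)OC[C@H]1Cc1ccccc1 | intermediate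
13 | (2R,3R)-2-[5,7-bis(benzyloxy)-4-oxo-4H-chromen-8-yl]-3-[4-(benzyloxy)phenyl]-3-hydroxy-1-(morpholin-4-yl)propan-1-one | O=C([C@H](c1c(OCc2ccccc2)cc(OCc2ccccc2)c2c(=O)ccoc12)[C@@H](O)c1ccc(OCc2ccccc2)cc1)N1CCOCC1 | intermediate
14 | (2R,3R)-2-[5,7-bis(benzyloxy)-4-oxo-4H-chromen-8-yl]-3-[4-(benzyloxy)phenyl]-1-(morpholin-4-yl)-3-[(trimethylsilyl)oxy]propan-1-one | O=C([C@H](c1c(OCc2ccccc2)cc(OCc2ccccc2)c2c(=O)ccoc12)[C@@H](O[Si](C)(C)C)c1ccc(OCc2ccccc2)cc1)N1CCOCC1 | intermediate
15 | 3,5-bis(benzyloxy)phenol | Oc1cc(OCc2ccccc2)cc(OCc2ccccc2)c1 | starting material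
16 | 3,5-bis(benzyloxy)-2-bromophenol | Oc1cc(OCc2ccccc2)cc(OCc2ccccc2)c1Br | intermediate
17 | [3,5-bis(benzyloxy)-2-bromophenoxy]trimethylsilane | C[Si](C)(C)Oc1cc(OCc2ccccc2)cc(OCc2ccccc2)c1Br | intermediate
18 | lithium 3,5-bis(benzyloxy)-2-(trimethylsilyl)phenolate | [Li+].[O-]c1cc(OCc2ccccc2)cc(OCc2ccccc2)c1[Si](C)(C)C | intermediate
19 | 3,5-bis(benzyloxy)-2-(trimethylsilyl)phenyl trifluoromethanesulfonate | C[Si](C)(C)c1c(OS(=O)(=O)C(F)(F)F)cc(OCc2ccccc2)cc1OCc1ccccc1 | intermediate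
20 | 3,5-bis(benzyloxy)benzyne (1,2-didehydro-3,5-bis(benzyloxy)benzene) | C1#CC(OCc2ccccc2)=CC(OCc2ccccc2)=C1 | intermediate
21 | caesium (2R,3R)-5,7-bis(benzyloxy)-2-[4-(benzyloxy)phenyl]-3-[5,7-bis(benzyloxy)-4-oxo-4H-chromen-8-yl]-4-(morpholin-4-yl)chroman-4-olate (C4 unassigned) | [Cs+].[O-]C1(N2CCOCC2)c2c(OCc3ccccc3)cc(OCc3ccccc3)cc2O[C@@H](c2ccc(OCc3ccccc3)cc2)[C@H]1c1c(OCc2ccccc2)cc(OCc2ccccc2)c2c(=O)ccoc12 | intermediate
22 | (2R,3R)-5,7-bis(benzyloxy)-2-[4-(benzyloxy)phenyl]-3-[5,7-bis(benzyloxy)-4-oxo-4H-chromen-8-yl]chroman-4-one (2,3-cis) | O=C1c2c(OCc3ccccc3)cc(OCc3ccccc3)cc2O[C@@H](c2ccc(OCc3ccccc3)cc2)[C@H]1c1c(OCc2ccccc2)cc(OCc2ccccc2)c2c(=O)ccoc12 | intermediate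
23 | (2R,3S)-5,7-bis(benzyloxy)-2-[4-(benzyloxy)phenyl]-3-[5,7-bis(benzyloxy)-4-oxo-4H-chromen-8-yl]chroman-4-one (2,3-trans) | O=C1c2c(OCc3ccccc3)cc(OCc3ccccc3)cc2O[C@@H](c2ccc(OCc3ccccc3)cc2)[C@@H]1c1c(OCc2ccccc2)cc(OCc2ccccc2)c2c(=O)ccoc12 | intermediate
24 | (4-methoxyphenyl)boronic acid | COc1ccc(B(O)O)cc1 | starting material
25 | (2S)-5,7-bis(benzyloxy)-8-{(2R,3S)-5,7-bis(benzyloxy)-2-[4-(benzyloxy)phenyl]-4-oxochroman-3-yl}-2-(4-methoxyphenyl)chroman-4-one | COc1ccc([C@@H]2CC(=O)c3c(OCc4ccccc4)cc(OCc4ccccc4)c([C@@H]4C(=O)c5c(OCc6ccccc6)cc(OCc6ccccc6)cc5O[C@H]4c4ccc(OCc5ccccc5)cc4)c3O2)cc1 | intermediate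
26 | (2S)-8-[(2R,3S)-5,7-dihydroxy-2-(4-hydroxyphenyl)-4-oxochroman-3-yl]-5,7-dihydroxy-2-(4-methoxyphenyl)chroman-4-one (CNP0140544.1) | COc1ccc([C@@H]2CC(=O)c3c(O)cc(O)c([C@@H]4C(=O)c5c(O)cc(O)cc5O[C@H]4c4ccc(O)cc4)c3O2)cc1 | target

**Step count and risks**

Total steps: 14. Longest linear sequence: 12 (steps 1–8 and 11–14); the aryne precursor 19 comes from a two-step branch (steps 9–10).

Steps most likely to fail:

1. Step 11 (Proposed new method). What may go wrong: the aryl anion is protonated before it reaches the amide carbonyl, or the alkoxide fragments by retro-aldol, so the O-arylated but uncyclised ether (or cleavage products) results. Fallback with known chemistry, from 13 back to 22: the O–aryl bond is made on its own by addition of the neutral hydroxyl of 13 to aryne 20 (19, CsF, MeCN, rt), where the proton quenches the aryl anion, to give (2R,3R)-3-[3,5-bis(benzyloxy)phenoxy]-2-[5,7-bis(benzyloxy)-4-oxo-4H-chromen-8-yl]-3-[4-(benzyloxy)phenyl]-1-(morpholin-4-yl)propan-1-one F1. Ring C is then closed in a separate electrophilic operation, an intramolecular Friedel–Crafts acylation of the symmetric phloroglucinol-type ring by the amide activated with Tf2O/2-chloropyridine (CH2Cl2, −78 to 0 °C, then aqueous NaHCO3); either ortho position gives the same product, 22.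

2. Step 13. What may go wrong: poor facial selectivity, because the stereocentres of unit 1 sit next to O1 of the chromone and may oppose the ligand (mismatched pair). Fallback, from 23 back to 25: catalyst control is given up; the same boronic acid 24 is added with an achiral catalyst (Pd(OCOCF3)2/2,2'-bipyridine, aqueous ClCH2CH2Cl, 60 °C) under substrate control, and 25 is separated by chromatography from its diastereomer, the unit 2 epimer (2R)-5,7-bis(benzyloxy)-8-{(2R,3S)-5,7-bis(benzyloxy)-2-[4-(benzyloxy)phenyl]-4-oxochroman-3-yl}-2-(4-methoxyphenyl)chroman-4-one F2.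

3. Step 6. What may go wrong: incomplete enolisation because the chromone carbonyl sequesters the boron triflate, or addition of the boron enolate to the boron-activated chromone of a second molecule. Fallback, from 5 back to 13: the carbinol is set by ketone reduction instead of aldol addition.
   - Crossed Claisen acylation of 5 (LiHMDS, THF, −78 °C; 4-(benzyloxy)benzoyl chloride) gives tert-butyl 2-[5,7-bis(benzyloxy)-4-oxo-4H-chromen-8-yl]-3-[4-(benzyloxy)phenyl]-3-oxopropanoate F3.
   - Noyori–Ikariya transfer hydrogenation (RuCl(p-cymene)[(R,R)-TsDPEN], HCO2H/Et3N) is expected to give the (3R)-carbinol, tert-butyl (3R)-2-[5,7-bis(benzyloxy)-4-oxo-4H-chromen-8-yl]-3-[4-(benzyloxy)phenyl]-3-hydroxypropanoate F4; the labile C2 centre is immaterial.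
   - TFA/CH2Cl2 gives (3R)-2-[5,7-bis(benzyloxy)-4-oxo-4H-chromen-8-yl]-3-[4-(benzyloxy)phenyl]-3-hydroxypropanoic acid F5.
   - Coupling with morpholine (EDC·HCl, HOBt, CH2Cl2) gives 13, possibly with its C2 epimer (2S,3R)-2-[5,7-bis(benzyloxy)-4-oxo-4H-chromen-8-yl]-3-[4-(benzyloxy)phenyl]-3-hydroxy-1-(morpholin-4-yl)propan-1-one F6; both go forward because C3 of the chromanone is equilibrated in step 12.

Further compounds
F1 | step 11 | (2R,3R)-3-[3,5-bis(benzyloxy)phenoxy]-2-[5,7-bis(benzyloxy)-4-oxo-4H-chromen-8-yl]-3-[4-(benzyloxy)phenyl]-1-(morpholin-4-yl)propan-1-one | O=C([C@H](c1c(OCc2ccccc2)cc(OCc2ccccc2)c2c(=O)ccoc12)[C@@H](Oc1cc(OCc2ccccc2)cc(OCc2ccccc2)c1)c1ccc(OCc2ccccc2)cc1)N1CCOCC1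
F2 | step 13 | (2R)-5,7-bis(benzyloxy)-8-{(2R,3S)-5,7-bis(benzyloxy)-2-[4-(benzyloxy)phenyl]-4-oxochroman-3-yl}-2-(4-methoxyphenyl)chroman-4-one | COc1ccc([C@H]2CC(=O)c3c(OCc4ccccc4)cc(OCc4ccccc4)c([C@@H]4C(=O)c5c(OCc6ccccc6)cc(OCc6ccccc6)cc5O[C@H]4c4ccc(OCc5ccccc5)cc4)c3O2)cc1
F3 | step 6 | tert-butyl 2-[5,7-bis(benzyloxy)-4-oxo-4H-chromen-8-yl]-3-[4-(benzyloxy)phenyl]-3-oxopropanoate | CC(C)(C)OC(=O)C(c1c(OCc2ccccc2)cc(OCc2ccccc2)c2c(=O)ccoc12)C(=O)c1ccc(OCc2ccccc2)cc1
F4 | step 6 | tert-butyl (3R)-2-[5,7-bis(benzyloxy)-4-oxo-4H-chromen-8-yl]-3-[4-(benzyloxy)phenyl]-3-hydroxypropanoate | CC(C)(C)OC(=O)C(c1c(OCc2ccccc2)cc(OCc2ccccc2)c2c(=O)ccoc12)[C@@H](O)c1ccc(OCc2ccccc2)cc1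
F5 | step 6 | (3R)-2-[5,7-bis(benzyloxy)-4-oxo-4H-chromen-8-yl]-3-[4-(benzyloxy)phenyl]-3-hydroxypropanoic acid | OC(=O)C(c1c(OCc2ccccc2)cc(OCc2ccccc2)c2c(=O)ccoc12)[C@@H](O)c1ccc(OCc2ccccc2)cc1
F6 | step 6 | (2S,3R)-2-[5,7-bis(benzyloxy)-4-oxo-4H-chromen-8-yl]-3-[4-(benzyloxy)phenyl]-3-hydroxy-1-(morpholin-4-yl)propan-1-one | O=C([C@@H](c1c(OCc2ccccc2)cc(OCc2ccccc2)c2c(=O)ccoc12)[C@@H](O)c1ccc(OCc2ccccc2)cc1)N1CCOCC1
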